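The dimer is cut at the interflavan bond C4–C6′ (primes mark the lower unit) into a C4-activated, benzylated epigallocatechin gallate, made from natural epigallocatechin, and a gallocatechin nucleophile whose ring C is built. The key step exploits that C2′ with its pyrogallol ring B is a galloyl carbon and O1′–C2′ an aryl ester bond. A 2-allylphenyl tri-O-benzylgallate is methylenated and cyclized in one pot by Cp2Ti(μ-CH2)(μ-Cl)AlMe2, a ring-closing olefinic ester metathesis that forges C2′=C3′ of a flav-2-ene. Reagent-controlled hydroboration of this enol ether then sets C2′ and C3′ trans, and bromine caps at both C8 positions steer the union to C6′.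

Key step: step 4

Remark on the chemistry: the target is read as epigallocatechin 3-O-gallate-(4β→6)-gallocatechin (upper unit 2R,3R with the C4 aryl bond β, that is 2,3-cis-3,4-trans; lower unit 2R,3S). The sense of induction in step 5 is assigned by analogy with 1-arylcycloalkenes; if the flavene responds in the opposite sense, IpcBH2 from (−)-α-pinene would be used instead.

Step 1
Reactants: 1 3,5-bis(benzyloxy)phenol
Product: 2 1-(allyloxy)-3,5-bis(benzyloxy)benzene
Conditions: allyl bromide, K2CO3, acetone, reflux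
Reagents that add atoms: allyl bromide, C=CCBr
Why: Williamson ether synthesis; the phenoxide should be O-alkylated cleanly by the allylic bromide.

Step 2
Reactants: 2 1-(allyloxy)-3,5-bis(benzyloxy)benzene
Product: 3 2-allyl-3,5-bis(benzyloxy)phenol
Conditions: N,N-diethylaniline, 195 °C, argon
Reagents that add atoms: none
Why: Aromatic Claisen rearrangement; the two ortho positions are equivalent, so a single allylphenol should form, and its freed hydroxyl is the future O1′.

Step 3
Reactants: 3 2-allyl-3,5-bis(benzyloxy)phenol; 4 3,4,5-tris(benzyloxy)benzoic acid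
Product: 5 2-allyl-3,5-bis(benzyloxy)phenyl 3,4,5-tris(benzyloxy)benzoate
Conditions: DCC, DMAP (cat.), CH2Cl2, 0 °C to rt
Reagents that add atoms: none
Why: Steglich esterification of the phenol; the ester carbon is the future C2′ and carries ring B.

Step 4
Reactants: 5 2-allyl-3,5-bis(benzyloxy)phenyl 3,4,5-tris(benzyloxy)benzoate
Product: 7 5,7-bis(benzyloxy)-2-[3,4,5-tris(benzyloxy)phenyl]-4H-chromene (penta-O-benzyl flav-2-ene), via enol ether 6 (not isolated)
Conditions: Cp2Ti(μ-CH2)(μ-Cl)AlMe2 (Tebbe reagent, 4 equiv), THF, 0 to 25 °C, then reflux; aq NaOH quench; Et3N-deactivated silica, argon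
Reagents that add atoms: none
Why: Cp2Ti=CH2 released from the reagent methylenates the electrophilic aryl ester carbonyl through an oxatitanacyclobutane to give enol ether 6; on heating, excess titanium methylidene exchanges with the terminal allyl alkene (titanacyclobutane, loss of ethylene) and the resulting alkylidene closes onto the 1,1-disubstituted enol ether by intramolecular (2+2) cycloaddition and cycloreversion, forming C2′=C3′. The closest known reaction type is the one-pot olefinic ester cyclization to cyclic enol ethers with Tebbe-type reagents (carbonyl methylenation followed by ring-closing metathesis). Ring C closes as a six-membered ring by ring-closing metathesis; the aryl oxygen and the benzylic CH2 hold both alkenes ortho on ring A, so only the 4H-chromene can form. No stereocenter is created; the step fixes the regiochemistry (O1′ and ring B on C2′, unsubstituted C3′, C4′ methylene) on which the hydroboration depends. The selectivity needed is carbonyl methylenation before alkene exchange and cyclization instead of dimerization, secured by the oxophilicity of the titanium methylidene, the ortho tether and dilution; the acid- and air-sensitive flav-2-ene is quenched with base and carried on at once.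

Step 5
Reactants: 7 5,7-bis(benzyloxy)-2-[3,4,5-tris(benzyloxy)phenyl]-4H-chromene
Product: 9 (2R,3S)-5,7-bis(benzyloxy)-2-[3,4,5-tris(benzyloxy)phenyl]chroman-3-ol (penta-O-benzyl-gallocatechin), via alkylborane 8 (not isolated)
Conditions: IpcBH2 from (+)-α-pinene [freed from (IpcBH2)2·TMEDA with BF3·OEt2, filtered], THF, −25 °C; then NaOH, H2O2, 0 °C to rt
Reagents that add atoms: hydrogen peroxide, OO
Why: Brown asymmetric hydroboration–oxidation; boron should add to C3′, the nucleophilic β-carbon of the aryl enol ether, and hydrogen to C2′ on the same face selected by the isopinocampheyl group, and oxidation with retention gives the 2,3-trans (2R,3S) alcohol.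

Step 6
Reactants: 9 (2R,3S)-5,7-bis(benzyloxy)-2-[3,4,5-tris(benzyloxy)phenyl]chroman-3-ol
Product: 10 (2R,3S)-8-bromo-5,7-bis(benzyloxy)-2-[3,4,5-tris(benzyloxy)phenyl]chroman-3-ol
Conditions: NBS (1.0 equiv), CH2Cl2, −78 to 0 °C
Reagents that add atoms: N-bromosuccinimide, O=C1CCC(=O)N1Br
Why: Electrophilic aromatic bromination; ring A is the most electron-rich ring and its less hindered C8 position should react first, leaving C6 as the only free ring A carbon.

Step 7
Reactants: 11 (−)-epigallocatechin (EGC, 2R,3R)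
Product: 12 5,7,3′,4′,5′-penta-O-benzyl-(−)-epigallocatechin (free C3 hydroxyl)
Conditions: BnBr (5.5 equiv), K2CO3, DMF, 0 °C to rt, argon
Reagents that add atoms: benzyl bromide, BrCc1ccccc1
Why: Williamson benzylation; carbonate should deprotonate only the five phenols, so the secondary C3 alcohol stays free, and the mild, oxygen-free conditions should spare the C2 configuration.

Step 8
Reactants: 12 penta-O-benzyl-(−)-epigallocatechin; 4 3,4,5-tris(benzyloxy)benzoic acid
Product: 13 octa-O-benzyl-EGCG (penta-O-benzyl-epigallocatechin 3-O-[3,4,5-tris(benzyloxy)benzoate])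
Conditions: DCC, DMAP, CH2Cl2, 0 °C to rt
Reagents that add atoms: none
Why: Steglich esterification of the only free hydroxyl; O-acylation leaves the C3 configuration (3R) untouched and installs the protected galloyl group of the upper unit.

Step 9
Reactants: 13 octa-O-benzyl-EGCG
Product: 14 8-bromo-octa-O-benzyl-EGCG
Conditions: NBS (1.0 equiv), CH2Cl2, −78 to 0 °C
Reagents that add atoms: N-bromosuccinimide, O=C1CCC(=O)N1Br
Why: Electrophilic aromatic bromination at C8 of ring A caps the most nucleophilic site of the future electrophile, so that it cannot condense with itself.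

Step 10
Reactants: 14 8-bromo-octa-O-benzyl-EGCG
Product: 15 4β-(2-ethoxyethoxy)-8-bromo-octa-O-benzyl-EGCG (2R,3R; C4 alkoxy trans to the C3 ester)
Conditions: DDQ, HOCH2CH2OEt, CH2Cl2, rt
Reagents that add atoms: 2-ethoxyethanol, CCOCCO
Why: Benzylic oxidation; DDQ abstracts the C4 hydride to a ring A-stabilised cation that the alcohol should capture anti to the C3 ester.

Step 11
Reactants: 15 4β-(2-ethoxyethoxy)-8-bromo-octa-O-benzyl-EGCG; 10 (2R,3S)-8-bromo-5,7-bis(benzyloxy)-2-[3,4,5-tris(benzyloxy)phenyl]chroman-3-ol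
Product: 16 protected dimer 8-bromo-octa-O-benzyl-EGCG-(4β→6)-8-bromo-penta-O-benzyl-gallocatechin (upper unit 2,3-cis-3,4-trans; lower unit 2R,3S)
Conditions: TMSOTf (0.3 equiv), 10 (3 equiv), CH2Cl2, 4 Å MS, −78 to −40 °C; Et3N quench
Reagents that add atoms: none
Why: Lewis acid-catalysed Friedel–Crafts flavan coupling; the C4 cation, shielded on one face by the C3 gallate, should be attacked by C6′ of 10 (C8′ is blocked by bromine) anti to the ester, setting the 3,4-trans interflavan bond.

Step 12
Reactants: 16 protected dimer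
Product: 17 epigallocatechin 3-O-gallate-(4β→6)-gallocatechin (target)
Conditions: H2 (1 atm), Pd(OH)2/C, THF/MeOH/H2O, rt; filtration, Sephadex LH-20
Reagents that add atoms: none
Why: Hydrogenolysis should remove all thirteen benzyl ethers and both aryl bromides in one operation without touching the ester, the interflavan bond or the stereocenters.

Compound list
1 | 3,5-bis(benzyloxy)phenol | Oc1cc(OCc2ccccc2)cc(OCc2ccccc2)c1 | starting material
2 | 1-(allyloxy)-3,5-bis(benzyloxy)benzene | C=CCOc1cc(OCc2ccccc2)cc(OCc2ccccc2)c1 | intermediate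
3 | 2-allyl-3,5-bis(benzyloxy)phenol | C=CCc1c(O)cc(OCc2ccccc2)cc1OCc1ccccc1 | intermediate
4 | 3,4,5-tris(benzyloxy)benzoic acid | OC(=O)c1cc(OCc2ccccc2)c(OCc2ccccc2)c(OCc2ccccc2)c1 | starting material
5 | 2-allyl-3,5-bis(benzyloxy)phenyl 3,4,5-tris(benzyloxy)benzoate | C=CCc1c(OC(=O)c2cc(OCc3ccccc3)c(OCc3ccccc3)c(OCc3ccccc3)c2)cc(OCc2ccccc2)cc1OCc1ccccc1 | intermediate
6 | 2-allyl-3,5-bis(benzyloxy)phenyl 1-[3,4,5-tris(benzyloxy)phenyl]vinyl ether | C=CCc1c(OC(=C)c2cc(OCc3ccccc3)c(OCc3ccccc3)c(OCc3ccccc3)c2)cc(OCc2ccccc2)cc1OCc1ccccc1 | intermediate (not isolated)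
7 | 5,7-bis(benzyloxy)-2-[3,4,5-tris(benzyloxy)phenyl]-4H-chromene | C1=C(c2cc(OCc3ccccc3)c(OCc3ccccc3)c(OCc3ccccc3)c2)Oc2cc(OCc3ccccc3)cc(OCc3ccccc3)c2C1 | intermediate
8 | 3-(isopinocampheylboryl) analogue of 9 (boron in place of the C3 oxygen, trans to the C2 aryl) | C[C@H]1[C@H](B[C@H]2Cc3c(OCc4ccccc4)cc(OCc4ccccc4)cc3O[C@@H]2c2cc(OCc3ccccc3)c(OCc3ccccc3)c(OCc3ccccc3)c2)C[C@@H]2C[C@H]1C2(C)C | intermediate (not isolated)
9 | (2R,3S)-5,7-bis(benzyloxy)-2-[3,4,5-tris(benzyloxy)phenyl]chroman-3-ol | O[C@H]1Cc2c(OCc3ccccc3)cc(OCc3ccccc3)cc2O[C@@H]1c1cc(OCc2ccccc2)c(OCc2ccccc2)c(OCc2ccccc2)c1 | intermediate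
10 | (2R,3S)-8-bromo-5,7-bis(benzyloxy)-2-[3,4,5-tris(benzyloxy)phenyl]chroman-3-ol | O[C@H]1Cc2c(OCc3ccccc3)cc(OCc3ccccc3)c(Br)c2O[C@@H]1c1cc(OCc2ccccc2)c(OCc2ccccc2)c(OCc2ccccc2)c1 | intermediate
11 | (−)-epigallocatechin (2R,3R) | O[C@@H]1Cc2c(O)cc(O)cc2O[C@@H]1c1cc(O)c(O)c(O)c1 | starting material
12 | 5,7,3′,4′,5′-penta-O-benzyl-(−)-epigallocatechin | O[C@@H]1Cc2c(OCc3ccccc3)cc(OCc3ccccc3)cc2O[C@@H]1c1cc(OCc2ccccc2)c(OCc2ccccc2)c(OCc2ccccc2)c1 | intermediate
13 | octa-O-benzyl-EGCG | O=C(O[C@@H]1Cc2c(OCc3ccccc3)cc(OCc3ccccc3)cc2O[C@@H]1c1cc(OCc2ccccc2)c(OCc2ccccc2)c(OCc2ccccc2)c1)c1cc(OCc2ccccc2)c(OCc2ccccc2)c(OCc2ccccc2)c1 | intermediate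
14 | 8-bromo-octa-O-benzyl-EGCG | O=C(O[C@@H]1Cc2c(OCc3ccccc3)cc(OCc3ccccc3)c(Br)c2O[C@@H]1c1cc(OCc2ccccc2)c(OCc2ccccc2)c(OCc2ccccc2)c1)c1cc(OCc2ccccc2)c(OCc2ccccc2)c(OCc2ccccc2)c1 | intermediate
15 | 4β-(2-ethoxyethoxy)-8-bromo-octa-O-benzyl-EGCG | O=C(O[C@@H]1[C@@H](OCCOCC)c2c(OCc3ccccc3)cc(OCc3ccccc3)c(Br)c2O[C@@H]1c1cc(OCc2ccccc2)c(OCc2ccccc2)c(OCc2ccccc2)c1)c1cc(OCc2ccccc2)c(OCc2ccccc2)c(OCc2ccccc2)c1 | intermediate
16 | 8-bromo-octa-O-benzyl-EGCG-(4β→6)-8-bromo-penta-O-benzyl-gallocatechin | O=C(O[C@@H]1[C@@H](c2c(OCc4ccccc4)c(Br)c3c(c2OCc2ccccc2)C[C@H](O)[C@@H](c2cc(OCc4ccccc4)c(OCc4ccccc4)c(OCc4ccccc4)c2)O3)c2c(OCc3ccccc3)cc(OCc3ccccc3)c(Br)c2O[C@@H]1c1cc(OCc2ccccc2)c(OCc2ccccc2)c(OCc2ccccc2)c1)c1cc(OCc2ccccc2)c(OCc2ccccc2)c(OCc2ccccc2)c1 | intermediate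
17 | epigallocatechin 3-O-gallate-(4β→6)-gallocatechin | O=C(O[C@@H]1[C@@H](c2c(O)cc3c(c2O)C[C@H](O)[C@@H](c2cc(O)c(O)c(O)c2)O3)c2c(O)cc(O)cc2O[C@@H]1c1cc(O)c(O)c(O)c1)c1cc(O)c(O)c(O)c1 | target

Total step count: 12. Longest linear sequence: 8 steps (steps 1 to 6, then 11 and 12); the upper unit is made in steps 7 to 10 and joins at step 11.

Steps most likely to fail

Step 4. The metathesis stage may stall at the hindered aryl enol ether. The product may also be lost by acid-promoted hydrolysis, by double-bond migration into the 2H-chromene, or by air oxidation towards a flavylium ion. The fallback sets out from 5 and separates the two events. The ester is methylenated with Cp2TiMe2 (toluene, 70 °C) and enol ether 6 is isolated on base-washed silica. The ring is then closed with the ruthenium carbene of the second-generation Grubbs catalyst (H2IMes)(PCy3)Cl2Ru=CHPh in toluene at 80 °C under argon, coming back to the route at 7. This fallback makes no compound outside the list (F0).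

Step 5. Facial discrimination by the isopinocampheyl group may be poor on this bulky trisubstituted enol ether. The β-aryloxy borane may also eliminate and open ring C before oxidation. The fallback sets out from 7 and replaces asymmetric induction by resolution. Hydroboration with BH3·SMe2 at 0 °C and immediate NaOH/H2O2 oxidation should give the racemic trans-flavan-3-ol F1. This is esterified with (S)-2-methoxy-2-phenylacetic acid (DCC, DMAP), and the diastereomeric esters are separated by chromatography to give the (S)-O-methylmandelate of the (2R,3S)-alcohol F2. Methanolysis (K2CO3, MeOH/THF) comes back to the route at 9.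

Step 11. Attack by the hindered, bromine-deactivated C6′ position may be slow. The C4 cation could then be diverted by capture through the neighbouring galloyl carbonyl, by elimination to a flavene, or by reaction with ring A of another upper unit. The fallback sets out from 15 and changes the mode of activation from a hard Lewis acid on an oxygen leaving group to thiophilic activation of a sulfide. Compound 15 is converted with 2,6-dimethylbenzenethiol and BF3·OEt2 (CH2Cl2, −78 °C) into the 4β-(2,6-dimethylphenylthio) analogue of 15 F3. This is activated with AgOTf in CH2Cl2 at −78 °C in the presence of 10, so that the cation is formed irreversibly under non-protic conditions, and the sequence comes back to the route at 16.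

Further compounds
F0 | step 4 | none | none
F1 | step 5 | racemic trans-5,7-bis(benzyloxy)-2-[3,4,5-tris(benzyloxy)phenyl]chroman-3-ol (1:1 mixture of 9 and its enantiomer) | O[C@H]1Cc2c(OCc3ccccc3)cc(OCc3ccccc3)cc2O[C@@H]1c1cc(OCc2ccccc2)c(OCc2ccccc2)c(OCc2ccccc2)c1.O[C@@H]1Cc2c(OCc3ccccc3)cc(OCc3ccccc3)cc2O[C@H]1c1cc(OCc2ccccc2)c(OCc2ccccc2)c(OCc2ccccc2)c1
F2 | step 5 | (S)-2-methoxy-2-phenylacetate ester of 9 | CO[C@H](C(=O)O[C@H]1Cc2c(OCc3ccccc3)cc(OCc3ccccc3)cc2O[C@@H]1c1cc(OCc2ccccc2)c(OCc2ccccc2)c(OCc2ccccc2)c1)c1ccccc1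
F3 | step 11 | 4β-(2,6-dimethylphenylthio)-8-bromo-octa-O-benzyl-EGCG | O=C(O[C@@H]1[C@@H](Sc2c(C)cccc2C)c2c(OCc3ccccc3)cc(OCc3ccccc3)c(Br)c2O[C@@H]1c1cc(OCc2ccccc2)c(OCc2ccccc2)c(OCc2ccccc2)c1)c1cc(OCc2ccccc2)c(OCc2ccccc2)c(OCc2ccccc2)c1
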